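**Retrosynthetic overview**

1. Target 28 comes from tertiary propargylic alcohol 27 by Meyer–Schuster rearrangement and 27 from TES ether 26; the enone is carried as an alkyne so that the aryl aldehyde is the only chromophore in the photochemical step.
2. 26 comes from benzocyclobutenol 20 and dipalmitoyl peroxide 23 by alkoxide-triggered ring opening with acyloxy transfer to the benzylic carbon; 20 comes from the 7-methyl-8-formylchroman 18 by photoenolisation and 4π closure, which makes a temporary bond between the methyl carbon and the formyl carbon.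
3. Structural basis: the formyl group on C8 is ortho to the oxygenated benzylic carbon on C7, so the arene is an ortho-tolualdehyde oxidised at its methyl group. The other ortho neighbour, C8a, carries O1, which leads to the hydrogen-free quaternary C2, so only the C7 methyl group can deliver hydrogen to the excited carbonyl.
4. 18 comes from 16 by SNAr of the tertiary alkoxide on the fluoride ortho to CHO (O1–C8a bond), and 16 from 14 by fluorine-directed lithiation and formylation. 14 comes from epoxide 10 and acetylide 13; 10 from (R)-2-methylglycidol 6 and benzylic Grignard reagent 7 (C3–C4 bond); 7 from 3-fluoro-5-methoxytoluene 1.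
5. Ring order: benzene ring (purchased), then the pyran ring (step 8), then the transient cyclobutene ring (formed in step 9, opened again in step 11).

Key step: step 9

Remark: 20 and 24 are expected as both epimers at the carbinol carbon (one is drawn). That centre is erased in step 11, and C2, taken from 6, is not touched by any bond-breaking event.

**Route**

Step 1
Reactants: 1 3-fluoro-5-methoxytoluene
Product: 4 (2-fluoro-6-methoxy-4-methylphenyl)methanol, via aryllithium 2 (not isolated), via aldehyde 3 (not isolated)
Conditions: n-BuLi, THF, −78 °C; DMF, −78 °C; then MeOH, NaBH4, −78 → 0 °C; aq NH4Cl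
Reagents that add atoms: N,N-dimethylformamide, CN(C)C=O
Why: Directed ortho-lithiation should occur at the ring C–H flanked by F and OMe (the most acidic site, activated by both groups), and formylation with DMF followed by in-flask NaBH4 reduction of the aldehyde should give the benzylic alcohol; no stereocentre is formed.

Step 2
Reactants: 4 (2-fluoro-6-methoxy-4-methylphenyl)methanol
Product: 5 2-(chloromethyl)-1-fluoro-3-methoxy-5-methylbenzene
Conditions: SOCl2, DMF (cat.), CH2Cl2, 0 °C → rt; used crude
Reagents that add atoms: thionyl chloride, O=S(Cl)Cl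
Why: Deoxychlorination of an electron-rich benzylic alcohol through its chlorosulfite is a standard substitution, and the reactive chloride is taken on without storage.

Step 3
Reactants: 5 2-(chloromethyl)-1-fluoro-3-methoxy-5-methylbenzene; 6 (R)-2-methylglycidol
Product: 8 (2S)-4-(2-fluoro-6-methoxy-4-methylphenyl)-2-methylbutane-1,2-diol, via benzylic Grignard reagent 7 (not isolated)
Conditions: Mg, THF, 0 °C → rt (slow addition of 5, 2.4 equiv); then CuI (10 mol%), 6 (1.0 equiv), THF, −30 → 0 °C; aq NH4Cl
Reagents that add atoms: none
Why: Copper-catalysed Grignard opening of the 2,2-disubstituted epoxide takes place by SN2 attack at its unsubstituted CH2 after the first equivalent of 7 has deprotonated the hydroxyl group, so the quaternary stereocentre of 6 is carried over untouched and becomes C2 of the chroman (the descriptor changes from R to S only because the priorities change).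

Step 4
Reactants: 8 (2S)-4-(2-fluoro-6-methoxy-4-methylphenyl)-2-methylbutane-1,2-diol
Product: 10 (2S)-2-[2-(2-fluoro-6-methoxy-4-methylphenyl)ethyl]-2-methyloxirane, via primary tosylate 9 (not isolated)
Conditions: TsCl, Et3N, DMAP (cat.), CH2Cl2, 0 °C; then K2CO3, MeOH, rt
Reagents that add atoms: none
Why: Selective sulfonylation of the primary hydroxyl group (the tertiary one is inert) and 3-exo-tet Williamson closure by the tertiary alkoxide re-form an epoxide without breaking any bond at the stereocentre, so its configuration is retained.

Step 5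
Reactants: 11 2-methylbut-3-yn-2-ol
Product: 12 triethyl[(2-methylbut-3-yn-2-yl)oxy]silane
Conditions: TESCl, imidazole, DMAP (cat.), DMF, rt
Reagents that add atoms: chlorotriethylsilane, CC[Si](Cl)(CC)CC
Why: Standard silyl ether formation masks the tertiary propargylic hydroxyl group against the organometallic, basic and peroxide steps ahead, while remaining removable with fluoride at the end.

Step 6
Reactants: 12 triethyl[(2-methylbut-3-yn-2-yl)oxy]silane; 10 (2S)-2-[2-(2-fluoro-6-methoxy-4-methylphenyl)ethyl]-2-methyloxirane
Product: 14 (3S)-1-(2-fluoro-6-methoxy-4-methylphenyl)-3,7-dimethyl-7-(triethylsilyloxy)oct-5-yn-3-ol, via lithium acetylide 13 (not isolated)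
Conditions: n-BuLi, THF, −78 °C; BF3·OEt2, −78 °C; then 10, −78 °C; aq NaHCO3
Reagents that add atoms: none
Why: In this Yamaguchi–Hirao alkynylation the BF3-activated lithium acetylide opens the epoxide by SN2 attack at its CH2 terminus at −78 °C, so the tertiary carbinol stereocentre is again untouched.

Step 7
Reactants: 14 (3S)-1-(2-fluoro-6-methoxy-4-methylphenyl)-3,7-dimethyl-7-(triethylsilyloxy)oct-5-yn-3-ol
Product: 16 2-fluoro-3-[(3S)-3-hydroxy-3,7-dimethyl-7-(triethylsilyloxy)oct-5-yn-1-yl]-4-methoxy-6-methylbenzaldehyde, via dilithiated intermediate 15 (not isolated)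
Conditions: s-BuLi (2.3 equiv), PMDTA, THF, −78 °C; DMF, −78 °C; aq NH4Cl
Reagents that add atoms: N,N-dimethylformamide, CN(C)C=O
Why: Deprotonative ortho-lithiation with the non-chelating s-BuLi/PMDTA base is governed by C–H acidity and should occur next to fluorine rather than next to OMe (the first equivalent forms the tertiary alkoxide, which also disfavours deprotonation of the neighbouring propargylic CH2), and DMF formylates the aryllithium at −78 °C before fluoride loss can set in.

Step 8
Reactants: 16 2-fluoro-3-[(3S)-3-hydroxy-3,7-dimethyl-7-(triethylsilyloxy)oct-5-yn-1-yl]-4-methoxy-6-methylbenzaldehyde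
Product: 18 (2S)-5-methoxy-2,7-dimethyl-2-[4-methyl-4-(triethylsilyloxy)pent-2-yn-1-yl]chroman-8-carbaldehyde, via sodium alkoxide 17 (not isolated)
Conditions: NaH, THF–DMF (9:1), 0 °C → rt
Reagents that add atoms: none
Why: In this intramolecular SNAr (addition–elimination through a Meisenheimer adduct) the tertiary alkoxide displaces the fluoride activated by the ortho formyl group and closes the six-membered pyran ring by O–aryl bond formation, with retention at C2 because its C–O bond is not involved.

Step 9
Reactants: 18 (2S)-5-methoxy-2,7-dimethyl-2-[4-methyl-4-(triethylsilyloxy)pent-2-yn-1-yl]chroman-8-carbaldehyde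
Product: 20 benzocyclobutenol of the (2S)-chroman: a CH2–CH(OH) bridge fused across C7 (CH2) and C8 (CHOH), both carbinol epimers, via photoenol 19 (not isolated)
Conditions: hν (350–365 nm), degassed PhH (5 mM), 20 °C; concentration below 30 °C, neutral silica
Reagents that add atoms: none
Why: Excitation of the aryl aldehyde (n,π*) and intersystem crossing give a triplet that takes a hydrogen from the C7 methyl group through a six-membered transition state, and the biradical relaxes to two dienols: the one with OH turned towards the CH2 returns to 18 by 1,5-hydrogen shift, whereas 19 (OH turned away and hydrogen-bonded to O1) lives long enough to close. The closest known reaction is the photoenolisation of ortho-alkyl aryl aldehydes and ketones with collapse of the photoenol to a benzocyclobutenol (a Norrish–Yang-type photocyclisation). The four-membered ring closes by thermal conrotatory 4π electrocyclisation of 19, which joins the former methyl carbon to the former formyl carbon and restores the benzene ring. The new carbinol stereocentre has no controlling element, C2 being too remote, so both epimers are expected; this is immaterial because the centre is erased in step 11. The step needs site selectivity in hydrogen abstraction, which the substrate secures because only the C7 methyl hydrogens can reach the carbonyl oxygen (O1 leads to the hydrogen-free C2). It also needs closure to outrun dimerisation and oxygen capture of 19, which dilution and degassing secure, and 20 no longer absorbs the light used and should accumulate.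

Step 10
Reactants: 21 palmitoyl chloride (2 equiv relative to H2O2)
Product: 23 dipalmitoyl peroxide (dihexadecanoyl peroxide), via peroxyhexadecanoic acid 22 (not isolated)
Conditions: H2O2 (30% aq, 0.5 equiv relative to 21), pyridine, Et2O, 0 °C; kept cold, not heated
Reagents that add atoms: hydrogen peroxide, OO; palmitoyl chloride (second equivalent of 21), CCCCCCCCCCCCCCCC(=O)Cl
Why: Two successive Schotten–Baumann-type acylations of hydrogen peroxide, the first giving peracid 22 and the second, by another equivalent of 21 on its terminal peroxy oxygen, giving the diacyl peroxide, with pyridine as acid scavenger, are the standard preparation of symmetrical diacyl peroxides.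

Step 11
Reactants: 20 benzocyclobutenol of the (2S)-chroman; 23 dipalmitoyl peroxide
Product: 26 [(2S)-8-formyl-5-methoxy-2-methyl-2-[4-methyl-4-(triethylsilyloxy)pent-2-yn-1-yl]chroman-7-yl]methyl hexadecanoate, via potassium alkoxide 24 (not isolated), via dienolate 25 (not isolated)
Conditions: KH (1.05 equiv), THF, −40 → 0 °C; cannula filtration into 23 (1.5 equiv), THF–PhMe, −20 °C; aq NH4Cl/Na2S2O3
Reagents that add atoms: none
Why: Proposed new method: deprotonation gives alkoxide 24, whose oxy-anion-accelerated, strain-driven conrotatory 4π ring opening (O− rotating outward) should give the ortho-quinodimethane enolate 25 at or below 0 °C; its exocyclic CH2 carbon, the only nucleophilic carbon whose bonding restores the benzene ring, should attack the weak O–O bond of 23 in an SN2 displacement at oxygen that expels palmitate and unveils the aldehyde; KH is chosen so that no proton donor remains to quench 25 back to 18, and inverse addition into excess 23 keeps 25 away from the aldehyde being formed; the closest known reactions are the base-induced ring opening of benzocyclobutenols to ortho-formylbenzyl anions (trapped by protons or dienophiles) and the α-acyloxylation of enolates with dibenzoyl peroxide.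

Step 12
Reactants: 26 [(2S)-8-formyl-5-methoxy-2-methyl-2-[4-methyl-4-(triethylsilyloxy)pent-2-yn-1-yl]chroman-7-yl]methyl hexadecanoate
Product: 27 [(2S)-8-formyl-2-(4-hydroxy-4-methylpent-2-yn-1-yl)-5-methoxy-2-methylchroman-7-yl]methyl hexadecanoate
Conditions: HF·pyridine, pyridine, THF, 0 °C → rt
Reagents that add atoms: none
Why: Fluoride-mediated desilylation with buffered HF·pyridine should cleave the tertiary TES ether without touching the palmitate ester, the aldehyde or the alkyne.

Step 13
Reactants: 27 [(2S)-8-formyl-2-(4-hydroxy-4-methylpent-2-yn-1-yl)-5-methoxy-2-methylchroman-7-yl]methyl hexadecanoate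
Product: 28 [(2S)-8-formyl-5-methoxy-2-methyl-2-(4-methyl-2-oxopent-3-en-1-yl)chroman-7-yl]methyl hexadecanoate (target)
Conditions: Ph3PAuNTf2 (2 mol%), MeOH (1 equiv), PhMe, rt
Reagents that add atoms: none
Why: In this gold-catalysed Meyer–Schuster rearrangement, π-activation of the alkyne by the cationic gold complex induces a formal 1,3-shift of the tertiary hydroxyl group to an allenol that tautomerises to the β,β-dimethyl enone, under neutral conditions that should spare the β-aryloxy ketone (no retro-oxa-Michael opening at C2), the aldehyde and the ester.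

**Compound list**

1 | 3-fluoro-5-methoxytoluene | COc1cc(C)cc(F)c1 | starting material
2 | (2-fluoro-6-methoxy-4-methylphenyl)lithium | [Li]c1c(F)cc(C)cc1OC | intermediate
3 | 2-fluoro-6-methoxy-4-methylbenzaldehyde | COc1cc(C)cc(F)c1C=O | intermediate
4 | (2-fluoro-6-methoxy-4-methylphenyl)methanol | COc1cc(C)cc(F)c1CO | intermediate
5 | 2-(chloromethyl)-1-fluoro-3-methoxy-5-methylbenzene | COc1cc(C)cc(F)c1CCl | intermediate
6 | (R)-2-methylglycidol | OC[C@]1(C)CO1 | starting material
7 | (2-fluoro-6-methoxy-4-methylbenzyl)magnesium chloride | COc1cc(C)cc(F)c1C[Mg]Cl | intermediate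
8 | (2S)-4-(2-fluoro-6-methoxy-4-methylphenyl)-2-methylbutane-1,2-diol | OC[C@](O)(C)CCc1c(F)cc(C)cc1OC | intermediate
9 | (2S)-4-(2-fluoro-6-methoxy-4-methylphenyl)-2-hydroxy-2-methylbutyl 4-methylbenzenesulfonate | Cc1ccc(cc1)S(=O)(=O)OC[C@](O)(C)CCc1c(F)cc(C)cc1OC | intermediate
10 | (2S)-2-[2-(2-fluoro-6-methoxy-4-methylphenyl)ethyl]-2-methyloxirane | C[C@]1(CCc2c(F)cc(C)cc2OC)CO1 | intermediate
11 | 2-methylbut-3-yn-2-ol | CC(C)(O)C#C | starting material
12 | triethyl[(2-methylbut-3-yn-2-yl)oxy]silane | CC[Si](CC)(CC)OC(C)(C)C#C | intermediate
13 | lithium acetylide of 12 | CC[Si](CC)(CC)OC(C)(C)C#C[Li] | intermediate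
14 | (3S)-1-(2-fluoro-6-methoxy-4-methylphenyl)-3,7-dimethyl-7-(triethylsilyloxy)oct-5-yn-3-ol | CC[Si](CC)(CC)OC(C)(C)C#CC[C@@](C)(O)CCc1c(F)cc(C)cc1OC | intermediate
15 | dilithiated 14 (lithium alkoxide; lithium on the ring carbon between F and CH3) | CC[Si](CC)(CC)OC(C)(C)C#CC[C@@](C)(O[Li])CCc1c(F)c([Li])c(C)cc1OC | intermediate
16 | 2-fluoro-3-[(3S)-3-hydroxy-3,7-dimethyl-7-(triethylsilyloxy)oct-5-yn-1-yl]-4-methoxy-6-methylbenzaldehyde | CC[Si](CC)(CC)OC(C)(C)C#CC[C@@](C)(O)CCc1c(F)c(C=O)c(C)cc1OC | intermediate
17 | sodium alkoxide of 16 | CC[Si](CC)(CC)OC(C)(C)C#CC[C@@](C)(O[Na])CCc1c(F)c(C=O)c(C)cc1OC | intermediate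
18 | (2S)-5-methoxy-2,7-dimethyl-2-[4-methyl-4-(triethylsilyloxy)pent-2-yn-1-yl]chroman-8-carbaldehyde | Cc1cc(OC)c2c(c1C=O)O[C@](C)(CC#CC(C)(C)O[Si](CC)(CC)CC)CC2 | intermediate
19 | photoenol of 18: ortho-quinodimethane with exocyclic =CH2 on C7 and exocyclic =CH–OH on C8, OH turned away from the CH2 | O/C=C1/C(=C)C=C(OC)C2=C1O[C@](C)(CC#CC(C)(C)O[Si](CC)(CC)CC)CC2 | intermediate
20 | benzocyclobutenol: (2S)-chroman of 18 with CH2 (on C7) and CH(OH) (on C8) joined into a fused cyclobutene ring; both carbinol epimers, one drawn | COc1cc2C[C@@H](O)c2c2O[C@](C)(CC#CC(C)(C)O[Si](CC)(CC)CC)CCc12 | intermediate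
21 | palmitoyl chloride | CCCCCCCCCCCCCCCC(=O)Cl | starting material
22 | peroxyhexadecanoic acid (perpalmitic acid) | CCCCCCCCCCCCCCCC(=O)OO | intermediate
23 | dipalmitoyl peroxide | CCCCCCCCCCCCCCCC(=O)OOC(=O)CCCCCCCCCCCCCCC | intermediate
24 | potassium alkoxide of 20 | COc1cc2C[C@@H](O[K])c2c2O[C@](C)(CC#CC(C)(C)O[Si](CC)(CC)CC)CCc12 | intermediate
25 | potassium ortho-quinodimethane enolate: exocyclic =CH2 on C7, exocyclic =CH–OK on C8 | [K]O/C=C1/C(=C)C=C(OC)C2=C1O[C@](C)(CC#CC(C)(C)O[Si](CC)(CC)CC)CC2 | intermediate
26 | [(2S)-8-formyl-5-methoxy-2-methyl-2-[4-methyl-4-(triethylsilyloxy)pent-2-yn-1-yl]chroman-7-yl]methyl hexadecanoate | CCCCCCCCCCCCCCCC(=O)OCc1cc(OC)c2c(c1C=O)O[C@](C)(CC#CC(C)(C)O[Si](CC)(CC)CC)CC2 | intermediate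
27 | [(2S)-8-formyl-2-(4-hydroxy-4-methylpent-2-yn-1-yl)-5-methoxy-2-methylchroman-7-yl]methyl hexadecanoate | CCCCCCCCCCCCCCCC(=O)OCc1cc(OC)c2c(c1C=O)O[C@](C)(CC#CC(C)(C)O)CC2 | intermediate
28 | [(2S)-8-formyl-5-methoxy-2-methyl-2-(4-methyl-2-oxopent-3-en-1-yl)chroman-7-yl]methyl hexadecanoate | CCCCCCCCCCCCCCCC(=O)OCc1cc(OC)c2c(c1C=O)O[C@](C)(CC(=O)C=C(C)C)CC2 | target

**Step count**

Total: 13 steps. Longest linear sequence: 11 steps (steps 1–4, 6–9 and 11–13, from 1 to 28); steps 5 and 10 prepare the side-arm reagents 12 and 23.

**Steps most likely to fail**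

1. Step 11 (acyloxylative ring opening). The enolate may attack an acyl carbon of the peroxide instead of oxygen, may be oxidised by electron transfer with loss of the acyloxy fragment by decarboxylation, or may add to the aldehyde that is being formed. The fallback sets out from 20 and returns at 26, using only known reaction types. The same KH-induced ring opening is followed by inverse addition of the enolate to 1,2-dibromotetrachloroethane (THF, −78 °C), a standard positive-bromine quench of carbanions. This should give (2S)-7-(bromomethyl)-5-methoxy-2-methyl-2-[4-methyl-4-(triethylsilyloxy)pent-2-yn-1-yl]chroman-8-carbaldehyde F1. SN2 displacement of the benzylic bromide with caesium palmitate (palmitic acid, Cs2CO3, DMF, rt) should then give 26. The C–O bond is thereby made with reversed polarity, carboxylate as nucleophile and benzylic carbon as electrophile.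

2. Step 9 (photoenolisation and closure). The dienol may return to the aldehyde faster than it closes, so that long irradiation leads to secondary photoreactions and dimerisation, or the strained alcohol may reopen during isolation. The fallback sets out from 18 and returns at 26, bypassing step 11. Irradiation at the same wavelength in oxygen-saturated benzene should intercept the dienol by its known cycloaddition with ground-state oxygen, giving the cyclic peroxy hemiacetal (a 1,4-dihydro-2,3-benzodioxin-1-ol fused across C7 and C8) F2. Addition of PPh3 to the same flask should cleave the O–O bond and give (2S)-7-(hydroxymethyl)-5-methoxy-2-methyl-2-[4-methyl-4-(triethylsilyloxy)pent-2-yn-1-yl]chroman-8-carbaldehyde F3. Because this hydroxy aldehyde is expected to sit largely as its cyclic lactol and would be acylated at the lactol oxygen, it is not acylated directly but reduced without isolation with NaBH4 in MeOH to the (2S)-7,8-bis(hydroxymethyl)chroman F4. The C7 CH2OH group, which has only one ortho substituent, should be acylated in preference to the doubly flanked C8 CH2OH group with palmitoyl chloride and 2,4,6-collidine (CH2Cl2, −40 °C), giving the C7 monopalmitate with free C8 hydroxymethyl group F5. Oxidation of the remaining benzylic alcohol with MnO2 (CH2Cl2, rt) should then give 26.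

3. Step 7 (fluorine-directed lithiation and formylation). Metalation may occur next to OMe or at the propargylic CH2, leading to the regioisomeric aldehyde or to allene by-products, and the ortho-fluoro aryllithium may lose LiF if the temperature rises. The fallback sets out from 14 and returns at 16, replacing kinetic acidity by electrophilic regiocontrol. NBS in MeCN at 0 °C should brominate the ring para to OMe, the position between F and CH3, giving (3S)-1-(3-bromo-2-fluoro-6-methoxy-4-methylphenyl)-3,7-dimethyl-7-(triethylsilyloxy)oct-5-yn-3-ol F6. Treatment with n-BuLi (2.1 equiv, THF, −78 °C; alkoxide formation, then bromine–lithium exchange, which is faster than any deprotonation) and DMF should then give 16.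

**Further compounds**

F1 | step 11 | (2S)-7-(bromomethyl)-5-methoxy-2-methyl-2-[4-methyl-4-(triethylsilyloxy)pent-2-yn-1-yl]chroman-8-carbaldehyde | BrCc1cc(OC)c2c(c1C=O)O[C@](C)(CC#CC(C)(C)O[Si](CC)(CC)CC)CC2
F2 | step 9 | cyclic peroxy hemiacetal: CH2–O–O–CH(OH) bridge fused across C7 (CH2) and C8 (CHOH) of the (2S)-chroman, both hemiacetal epimers | COc1cc2COOC(O)c2c2O[C@](C)(CC#CC(C)(C)O[Si](CC)(CC)CC)CCc12
F3 | step 9 | (2S)-7-(hydroxymethyl)-5-methoxy-2-methyl-2-[4-methyl-4-(triethylsilyloxy)pent-2-yn-1-yl]chroman-8-carbaldehyde (open form drawn; in equilibrium with its lactol) | OCc1cc(OC)c2c(c1C=O)O[C@](C)(CC#CC(C)(C)O[Si](CC)(CC)CC)CC2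
F4 | step 9 | [(2S)-8-(hydroxymethyl)-5-methoxy-2-methyl-2-[4-methyl-4-(triethylsilyloxy)pent-2-yn-1-yl]chroman-7-yl]methanol | COc1cc(CO)c(CO)c2O[C@](C)(CC#CC(C)(C)O[Si](CC)(CC)CC)CCc12
F5 | step 9 | [(2S)-8-(hydroxymethyl)-5-methoxy-2-methyl-2-[4-methyl-4-(triethylsilyloxy)pent-2-yn-1-yl]chroman-7-yl]methyl hexadecanoate | CCCCCCCCCCCCCCCC(=O)OCc1cc(OC)c2c(c1CO)O[C@](C)(CC#CC(C)(C)O[Si](CC)(CC)CC)CC2
F6 | step 7 | (3S)-1-(3-bromo-2-fluoro-6-methoxy-4-methylphenyl)-3,7-dimethyl-7-(triethylsilyloxy)oct-5-yn-3-ol | CC[Si](CC)(CC)OC(C)(C)C#CC[C@@](C)(O)CCc1c(F)c(Br)c(C)cc1OC
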